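**Plan** (lignan numbering: C1 bears ring C, C2 and C3 bear the carboxyl groups, C4 is the vinylic CH, ring A is C4a–C8a)
1. The last cuts are the five O‑benzyl and three O‑methyl bonds. Before them come the side‑chain C=C (ring D aldehyde plus phosphonate) and the bond from O‑3' of ring C to the phosphonoacetate carbon.
2. The core cut takes C4–C4a and C1–C8a of ring B together. C4a and C8a are neighbouring carbons of ring A. Ring A carries equal oxygen groups at C6 and C7, so the derived 4,5‑dialkoxybenzyne is symmetric and takes up C4 and C1 of a four‑carbon diene with one outcome in either orientation.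
3. The diene C1=C2–C3=C4 is cut at C2–C3 into an α‑stannyl enoyl camphorsultam (from the ring C arylpropiolic acid) and methyl 2‑bromoacrylate.
4. Forward: rings A, C and D are bought as benzaldehydes, and ring B, the only ring made, closes in the aryne cycloaddition. The alkene is then moved from C2=C3 to C3=C4, the auxiliary is exchanged for OMe, O‑3' is freed, the side chain is joined and everything is unmasked.
5. Stereochemistry: C1 comes from face selection by the camphorsultam on the C2 carbonyl, and the epimers are separable diastereomers. C2 comes from equilibration to trans relative to C1. The (E)‑enol ether comes from a kinetically controlled Still–Gennari olefination.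

Key step: step 10

The route is written for the sultam enantiomer that covers the diene face that would lead to (1S), so the cycloadduct is drawn (1R). The two enantiomers of the sultam are equally available.

**Step 1**
Reactants: 1 3,4‑bis(benzyloxy)benzaldehyde
Product: 3 3,4‑bis(benzyloxy)phenol, via aryl formate 2 (not isolated)
Conditions: mCPBA, CH2Cl2, 0 °C → rt; then K2CO3 (cat.), MeOH, rt
Reagents that add atoms: mCPBA O=C(OO)c1cccc(Cl)c1
Why: In this Baeyer–Villiger (Dakin‑type) oxidation the electron‑rich aryl group migrates, and the formate is methanolysed under mild base that leaves the benzyl ethers alone.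

**Step 2**
Reactants: 3 3,4‑bis(benzyloxy)phenol
Product: 4 4,5‑bis(benzyloxy)‑2‑bromophenol
Conditions: NBS (1.0 equiv), MeCN, 0 °C
Reagents that add atoms: NBS O=C1CCC(=O)N1Br
Why: Electrophilic aromatic bromination should go to the open position that is ortho to OH and para to the 3‑benzyloxy group, the most activated and least hindered site.

**Step 3**
Reactants: 4 4,5‑bis(benzyloxy)‑2‑bromophenol
Product: 7 4,5‑bis(benzyloxy)‑2‑(trimethylsilyl)phenyl trifluoromethanesulfonate, via silyl ether 5 (not isolated), via lithium phenolate 6 (not isolated)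
Conditions: HMDS, THF, 70 °C, evaporate; n‑BuLi, THF, −78 °C; Tf2O, −78 → 0 °C
Reagents that add atoms: hexamethyldisilazane C[Si](C)(C)N[Si](C)(C)C; triflic anhydride O=S(=O)(OS(=O)(=O)C(F)(F)F)C(F)(F)F
Why: This is the standard route to ortho‑silylaryl triflates, namely O‑silylation, bromine–lithium exchange with retro‑Brook O‑to‑C silyl shift, and triflation of the released phenolate.

**Step 4**
Reactants: 8 4‑(benzyloxy)‑3‑hydroxybenzaldehyde
Product: 9 4‑(benzyloxy)‑3‑(methoxymethoxy)benzaldehyde
Conditions: MOMCl, iPr2NEt, CH2Cl2, 0 °C → rt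
Reagents that add atoms: chloromethyl methyl ether COCCl
Why: O‑Alkylation of the only free phenol gives a MOM ether that tolerates organolithium, tin, fluoride and amide‑base chemistry and later leaves under mild acid while the benzyl ethers stay.

**Step 5**
Reactants: 9 4‑(benzyloxy)‑3‑(methoxymethoxy)benzaldehyde
Product: 10 1‑(benzyloxy)‑4‑ethynyl‑2‑(methoxymethoxy)benzene
Conditions: dimethyl (1‑diazo‑2‑oxopropyl)phosphonate, K2CO3, MeOH, rt
Reagents that add atoms: Bestmann–Ohira reagent CC(=O)C(=[N+]=[N-])P(=O)(OC)OC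
Why: The Seyferth–Gilbert homologation in its Bestmann–Ohira form turns the aldehyde into the terminal alkyne under mildly basic conditions that are harmless to MOM and benzyl ethers.

**Step 6**
Reactants: 10 1‑(benzyloxy)‑4‑ethynyl‑2‑(methoxymethoxy)benzene
Product: 12 3‑[4‑(benzyloxy)‑3‑(methoxymethoxy)phenyl]prop‑2‑ynoic acid, via lithium acetylide 11 (not isolated)
Conditions: n‑BuLi (1.05 equiv), THF, −78 °C; CO2; 1 M HCl to pH 3, 0 °C
Reagents that add atoms: carbon dioxide O=C=O
Why: Deprotonation of the most acidic C–H and carboxylation of the acetylide is the routine way to arylpropiolic acids, and a brief cold acidification spares the MOM ether.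

**Step 7**
Reactants: 12 3‑[4‑(benzyloxy)‑3‑(methoxymethoxy)phenyl]prop‑2‑ynoic acid; 13 2,10‑camphorsultam of the handedness required for the (1R) cycloadduct of step 10
Product: 15 N‑{3‑[4‑(benzyloxy)‑3‑(methoxymethoxy)phenyl]prop‑2‑ynoyl}camphorsultam, via mixed pivalic anhydride 14 (not isolated)
Conditions: PivCl, Et3N, THF, −20 °C; then 13, LiCl, DMAP (cat.), −20 °C → rt
Reagents that add atoms: none
Why: N‑Acylation through the mixed anhydride, which is attacked at the less hindered alkynoyl carbonyl, avoids HCl and avoids the self‑condensing symmetric arylpropiolic anhydride.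

**Step 8**
Reactants: 15 N‑{3‑[4‑(benzyloxy)‑3‑(methoxymethoxy)phenyl]prop‑2‑ynoyl}camphorsultam
Product: 16 N‑{(E)‑3‑[4‑(benzyloxy)‑3‑(methoxymethoxy)phenyl]‑2‑(tributylstannyl)prop‑2‑enoyl}camphorsultam (ring C cis to the acyl group)
Conditions: Bu3SnH (slow addition), Pd(PPh3)4 (2 mol %), THF, 0 °C → rt
Reagents that add atoms: tributyltin hydride CCCC[SnH](CCCC)CCCC
Why: Hydrostannylation catalysed by zerovalent palladium is a syn addition that places H on the β carbon and tin on the α carbon of alkynoyl acceptors, so ring C and the acyl group end up cis.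

**Step 9**
Reactants: 16 α‑stannyl enoyl sultam; 17 methyl 2‑bromoacrylate
Product: 18 methyl (3Z)‑4‑[4‑(benzyloxy)‑3‑(methoxymethoxy)phenyl]‑2‑methylidene‑3‑(camphorsultam‑N‑carbonyl)but‑3‑enoate (diene C1=C2–C3=C4 in which ring C on C1 is cis to the acyl sultam)
Conditions: Pd(PPh3)4 (5 mol %), CuI (10 mol %), CsF (2 equiv), DMF, 40 °C, BHT (trace)
Reagents that add atoms: none
Why: Stille coupling with copper co‑catalysis and fluoride activation, the usual remedy for slow α‑stannyl acrylates, forms C2–C3 with retention of geometry and so puts ring C on the outer side of the s‑cis diene.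

**Step 10**
Reactants: 18 diene; 7 4,5‑bis(benzyloxy)‑2‑(trimethylsilyl)phenyl trifluoromethanesulfonate
Product: 20 methyl (1R)‑1‑[4‑(benzyloxy)‑3‑(methoxymethoxy)phenyl]‑6,7‑bis(benzyloxy)‑2‑(camphorsultam‑N‑carbonyl)‑1,4‑dihydronaphthalene‑3‑carboxylate, via 4,5‑bis(benzyloxy)benzyne 19 (not isolated)
Conditions: 7 (1.5 equiv, added over several hours), CsF (4 equiv), MeCN–toluene, 25 °C; minor C1 epimer removed by crystallisation or chromatography
Reagents that add atoms: none
Why: Proposed new method: fluoride attacks the silicon of 7, triflate leaves, and the symmetric aryne 19 adds in a concerted suprafacial (4+2) fashion to the s‑cis conformer of 18, forming C4–C4a and C1–C8a and closing ring B as a six‑membered carbocycle by intermolecular cycloaddition. The closest known reaction type is the aryne Diels–Alder reaction of acyclic acceptor‑substituted dienes that carry a camphorsultam on a terminal carbonyl group, whereas a 1‑aryl diene with acceptors on both inner carbons and the auxiliary on C2 has not been shown. Reactivity should hold because the very low aryne LUMO accepts even electron‑poor dienes, the two inner substituents disfavour the s‑trans form, and the electron‑rich ring C raises the diene HOMO. No regiochemical question arises, since the two aryne carbons are equivalent by symmetry. The one new stereocentre, C1, rests on diene face selectivity: squeezed between ring C and the C3 acrylate unit, the C2 acyl group is twisted out of the diene plane, so the bornane skeleton lies over one face next to C1 and the aryne should approach from the other, any minor epimer being a separable diastereomer. Chemoselectivity over the aryne ene reaction, styrene‑type addition through ring C and diene dimerisation is sought by releasing 19 slowly into a dilute solution of 18.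

**Step 11**
Reactants: 20 1,4‑dihydronaphthalene cycloadduct
Product: 23 methyl (1R,2S)‑1‑[4‑(benzyloxy)‑3‑(methoxymethoxy)phenyl]‑6,7‑bis(benzyloxy)‑2‑(camphorsultam‑N‑carbonyl)‑1,2‑dihydronaphthalene‑3‑carboxylate (1,2‑trans), via lithium dienolate 21 (not isolated), via cis epimer 22 (not isolated)
Conditions: LiHMDS (1.1 equiv), THF, −78 °C; AcOH (1.2 equiv), −78 °C; then DBU (0.3 equiv), → rt, argon
Reagents that add atoms: none
Why: This is a deconjugative isomerisation through a dienolate in which the pseudoaxial C1 aryl group of the boat‑shaped ring leaves C1–H near the ring plane and kinetically non‑acidic, a pseudoaxial C4–H vinylogous to the imide is removed instead, kinetic protonation occurs at the α carbon C2 anti to ring C (22), and DBU then equilibrates only C2, since C1–H is no longer activated, to the more stable trans (1R,2S) isomer.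

**Step 12**
Reactants: 23 trans‑1,2‑dihydronaphthalene acyl sultam
Product: 24 dimethyl (1R,2S)‑1‑[4‑(benzyloxy)‑3‑(methoxymethoxy)phenyl]‑6,7‑bis(benzyloxy)‑1,2‑dihydronaphthalene‑2,3‑dicarboxylate
Conditions: NaOMe (1.2 equiv), MeOH–THF, 0 °C → rt; AcOH quench
Reagents that add atoms: NaOMe C[O-].[Na+]
Why: Methanolysis of the N‑acyl sultam (nucleophilic acyl substitution) returns the auxiliary, exchange at the C3 methyl ester is degenerate, and the basic medium can only hold C2 at its thermodynamic trans configuration.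

**Step 13**
Reactants: 24 MOM‑protected dimethyl ester
Product: 25 dimethyl (1R,2S)‑1‑[4‑(benzyloxy)‑3‑hydroxyphenyl]‑6,7‑bis(benzyloxy)‑1,2‑dihydronaphthalene‑2,3‑dicarboxylate
Conditions: p‑TsOH·H2O (cat.), MeOH–CH2Cl2, 40 °C
Reagents that add atoms: none
Why: Acid‑catalysed acetal exchange removes the phenolic MOM group, while the benzyl ethers, the methyl esters in methanol and both stereocentres are unaffected.

**Step 14**
Reactants: 26 methyl 2‑[bis(2,2,2‑trifluoroethoxy)phosphoryl]acetate
Product: 27 methyl 2‑diazo‑2‑[bis(2,2,2‑trifluoroethoxy)phosphoryl]acetate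
Conditions: 4‑acetamidobenzenesulfonyl azide, DBU, MeCN, 0 °C → rt
Reagents that add atoms: 4‑acetamidobenzenesulfonyl azide CC(=O)Nc1ccc(cc1)S(=O)(=O)N=[N+]=[N-]
Why: Regitz diazo transfer onto the doubly activated methylene group of a phosphonoacetate is a general reaction.

**Step 15**
Reactants: 25 phenol; 27 diazophosphonoacetate
Product: 28 dimethyl (1R,2S)‑1‑{4‑(benzyloxy)‑3‑[1‑[bis(2,2,2‑trifluoroethoxy)phosphoryl]‑2‑methoxy‑2‑oxoethoxy]phenyl}‑6,7‑bis(benzyloxy)‑1,2‑dihydronaphthalene‑2,3‑dicarboxylate (epimer mixture at the phosphonate carbon)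
Conditions: Rh2(OAc)4 (2 mol %), toluene, 80 °C, slow addition of 27
Reagents that add atoms: none
Why: Rhodium‑carbenoid O–H insertion of diazophosphonoacetates into phenols is a known entry to α‑aryloxy phosphonoacetates, it outruns attack on the electron‑poor C3=C4 bond or the arenes, and the new carbon stereocentre is inconsequential because the next step erases it.

**Step 16**
Reactants: 28 α‑aryloxy phosphonate; 1 3,4‑bis(benzyloxy)benzaldehyde
Product: 30 trimethyl ester pentabenzyl ether of the target with (E)‑enol ether (ring D trans to the aryloxy oxygen and cis to CO2Me), via potassium phosphonate anion 29 (not isolated)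
Conditions: KHMDS (1.0 equiv), 18‑crown‑6, THF, −78 °C; then 1, −78 → −40 °C
Reagents that add atoms: none
Why: In the Still–Gennari form of the Horner–Wadsworth–Emmons olefination the electron‑poor trifluoroethyl phosphonate and the dissociated potassium ion make the first adduct collapse irreversibly, which places the aldehyde residue cis to the ester, the (E) geometry required, and the single equivalent of base is taken by the phosphonate as the most acidic C–H.

**Step 17**
Reactants: 30 trimethyl ester pentabenzyl ether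
Product: 31 (1R,2S)‑1‑{4‑(benzyloxy)‑3‑[(E)‑2‑[3,4‑bis(benzyloxy)phenyl]‑1‑carboxyethenoxy]phenyl}‑6,7‑bis(benzyloxy)‑1,2‑dihydronaphthalene‑2,3‑dicarboxylic acid
Conditions: LiOH, THF–MeOH–H2O, rt → 40 °C, argon; 1 M HCl to pH 2, 0 °C
Reagents that add atoms: LiOH [Li+].[OH-]
Why: Saponification is run while all phenols are still masked, so that no phenolate can push electrons into the enol‑ether acrylate and loosen its geometry, and C2 already has its thermodynamic configuration and stops enolising once the carboxylates form.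

**Step 18**
Reactants: 31 triacid pentabenzyl ether
Product: 32 (1R,2S)‑1‑{3‑[(E)‑1‑carboxy‑2‑(3,4‑dihydroxyphenyl)ethenoxy]‑4‑hydroxyphenyl}‑6,7‑dihydroxy‑1,2‑dihydronaphthalene‑2,3‑dicarboxylic acid (target)
Conditions: BCl3, pentamethylbenzene, CH2Cl2, −78 °C; then THF–H2O; exclusion of light and air
Reagents that add atoms: none
Why: Lewis‑acid debenzylation with a non‑basic benzyl‑cation scavenger cleaves aryl benzyl ethers at −78 °C without hydrogen, so both C=C bonds, the aryl vinyl ether (whose two C–O bonds are to sp2 carbons) and the stereocentres should survive.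

**Compound list**
1 | 3,4‑bis(benzyloxy)benzaldehyde | O=Cc1ccc(OCc2ccccc2)c(OCc2ccccc2)c1 | starting material
2 | 3,4‑bis(benzyloxy)phenyl formate | O=COc1ccc(OCc2ccccc2)c(OCc2ccccc2)c1 | intermediate (not isolated)
3 | 3,4‑bis(benzyloxy)phenol | Oc1ccc(OCc2ccccc2)c(OCc2ccccc2)c1 | intermediate
4 | 4,5‑bis(benzyloxy)‑2‑bromophenol | Oc1cc(OCc2ccccc2)c(OCc2ccccc2)cc1Br | intermediate
5 | [4,5‑bis(benzyloxy)‑2‑bromophenoxy]trimethylsilane | C[Si](C)(C)Oc1cc(OCc2ccccc2)c(OCc2ccccc2)cc1Br | intermediate (not isolated)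
6 | lithium 4,5‑bis(benzyloxy)‑2‑(trimethylsilyl)phenolate | [Li+].[O-]c1cc(OCc2ccccc2)c(OCc2ccccc2)cc1[Si](C)(C)C | intermediate (not isolated)
7 | 4,5‑bis(benzyloxy)‑2‑(trimethylsilyl)phenyl trifluoromethanesulfonate | C[Si](C)(C)c1cc(OCc2ccccc2)c(OCc2ccccc2)cc1OS(=O)(=O)C(F)(F)F | intermediate
8 | 4‑(benzyloxy)‑3‑hydroxybenzaldehyde | O=Cc1ccc(OCc2ccccc2)c(O)c1 | starting material
9 | 4‑(benzyloxy)‑3‑(methoxymethoxy)benzaldehyde | O=Cc1ccc(OCc2ccccc2)c(OCOC)c1 | intermediate
10 | 1‑(benzyloxy)‑4‑ethynyl‑2‑(methoxymethoxy)benzene | C#Cc1ccc(OCc2ccccc2)c(OCOC)c1 | intermediate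
11 | lithium acetylide of 10 | [Li+].[C-]#Cc1ccc(OCc2ccccc2)c(OCOC)c1 | intermediate (not isolated)
12 | 3‑[4‑(benzyloxy)‑3‑(methoxymethoxy)phenyl]prop‑2‑ynoic acid | OC(=O)C#Cc1ccc(OCc2ccccc2)c(OCOC)c1 | intermediate
13 | 2,10‑camphorsultam (one enantiomer; sultam configuration not encoded in the SMILES of 13 or of the compounds made from it) | CC1(C)C2CCC13CS(=O)(=O)NC3C2 | starting material
14 | mixed anhydride of 12 and pivalic acid | CC(C)(C)C(=O)OC(=O)C#Cc1ccc(OCc2ccccc2)c(OCOC)c1 | intermediate (not isolated)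
15 | N‑arylpropioloyl camphorsultam | CC1(C)C2CCC13CS(=O)(=O)N(C3C2)C(=O)C#Cc1ccc(OCc2ccccc2)c(OCOC)c1 | intermediate
16 | (E)‑α‑tributylstannyl enoyl sultam | CC1(C)C2CCC13CS(=O)(=O)N(C3C2)C(=O)/C(=C\c1ccc(OCc2ccccc2)c(OCOC)c1)[Sn](CCCC)(CCCC)CCCC | intermediate
17 | methyl 2‑bromoacrylate | C=C(Br)C(=O)OC | starting material
18 | (Z)‑1‑aryl diene 2‑acylsultam 3‑methyl ester | CC1(C)C2CCC13CS(=O)(=O)N(C3C2)C(=O)/C(=C\c1ccc(OCc2ccccc2)c(OCOC)c1)C(=C)C(=O)OC | intermediate
19 | 4,5‑bis(benzyloxy)benzyne | c1ccccc1COC1=CC#CC=C1OCc1ccccc1 | intermediate (not isolated)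
20 | (1R)‑1‑aryl‑1,4‑dihydronaphthalene 2‑acylsultam 3‑ester | CC1(C)C2CCC13CS(=O)(=O)N(C3C2)C(=O)C1=C(C(=O)OC)Cc2cc(OCc3ccccc3)c(OCc3ccccc3)cc2[C@H]1c1ccc(OCc2ccccc2)c(OCOC)c1 | intermediate
21 | lithium dienolate of 20 (C4 deprotonated) | CC1(C)C2CCC13CS(=O)(=O)N(C3C2)C([O-])=C1C(C(=O)OC)=Cc2cc(OCc3ccccc3)c(OCc3ccccc3)cc2[C@H]1c1ccc(OCc2ccccc2)c(OCOC)c1.[Li+] | intermediate (not isolated)
22 | (1R,2R)‑cis‑1,2‑dihydronaphthalene acyl sultam | CC1(C)C2CCC13CS(=O)(=O)N(C3C2)C(=O)[C@H]1C(C(=O)OC)=Cc2cc(OCc3ccccc3)c(OCc3ccccc3)cc2[C@H]1c1ccc(OCc2ccccc2)c(OCOC)c1 | intermediate (not isolated)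
23 | (1R,2S)‑trans‑1,2‑dihydronaphthalene acyl sultam | CC1(C)C2CCC13CS(=O)(=O)N(C3C2)C(=O)[C@@H]1C(C(=O)OC)=Cc2cc(OCc3ccccc3)c(OCc3ccccc3)cc2[C@H]1c1ccc(OCc2ccccc2)c(OCOC)c1 | intermediate
24 | (1R,2S)‑dimethyl ester, 3'‑OMOM | COC(=O)C1=Cc2cc(OCc3ccccc3)c(OCc3ccccc3)cc2[C@@H](c2ccc(OCc3ccccc3)c(OCOC)c2)[C@@H]1C(=O)OC | intermediate
25 | (1R,2S)‑dimethyl ester, 3'‑OH | COC(=O)C1=Cc2cc(OCc3ccccc3)c(OCc3ccccc3)cc2[C@@H](c2ccc(OCc3ccccc3)c(O)c2)[C@@H]1C(=O)OC | intermediate
26 | methyl 2‑[bis(2,2,2‑trifluoroethoxy)phosphoryl]acetate | COC(=O)CP(=O)(OCC(F)(F)F)OCC(F)(F)F | starting material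
27 | methyl 2‑diazo‑2‑[bis(2,2,2‑trifluoroethoxy)phosphoryl]acetate | COC(=O)C(=[N+]=[N-])P(=O)(OCC(F)(F)F)OCC(F)(F)F | intermediate
28 | α‑aryloxy phosphonoacetate (phosphonate carbon unassigned) | COC(=O)C1=Cc2cc(OCc3ccccc3)c(OCc3ccccc3)cc2[C@@H](c2ccc(OCc3ccccc3)c(OC(C(=O)OC)P(=O)(OCC(F)(F)F)OCC(F)(F)F)c2)[C@@H]1C(=O)OC | intermediate
29 | potassium salt of the phosphonate carbanion of 28 | COC(=O)C1=Cc2cc(OCc3ccccc3)c(OCc3ccccc3)cc2[C@@H](c2ccc(OCc3ccccc3)c(O[C-](C(=O)OC)P(=O)(OCC(F)(F)F)OCC(F)(F)F)c2)[C@@H]1C(=O)OC.[K+] | intermediate (not isolated)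
30 | (E)‑enol ether, trimethyl ester, pentabenzyl ether | COC(=O)C1=Cc2cc(OCc3ccccc3)c(OCc3ccccc3)cc2[C@@H](c2ccc(OCc3ccccc3)c(O/C(=C/c3ccc(OCc4ccccc4)c(OCc4ccccc4)c3)C(=O)OC)c2)[C@@H]1C(=O)OC | intermediate
31 | triacid pentabenzyl ether | O=C(O)C1=Cc2cc(OCc3ccccc3)c(OCc3ccccc3)cc2[C@@H](c2ccc(OCc3ccccc3)c(O/C(=C/c3ccc(OCc4ccccc4)c(OCc4ccccc4)c3)C(=O)O)c2)[C@@H]1C(=O)O | intermediate
32 | CNP0241205.1 | O=C(O)C1=Cc2cc(O)c(O)cc2[C@@H](c2ccc(O)c(O/C(=C/c3ccc(O)c(O)c3)C(=O)O)c2)[C@@H]1C(=O)O | target

**Total steps:** 18. **Longest linear sequence:** 14 (from 8 through steps 4–13 and 15–18).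

**Steps most likely to fail**

Step 10. The doubly acceptor‑substituted diene may add too slowly, so that self‑consumption of the aryne and dimerisation of the diene take over. The twisted auxiliary may also discriminate poorly between the two diene faces.
- The fallback uses known reaction types only. It sets out from 1, F11 and 9 and returns at 25, and ring B is closed by cationic cyclisation instead.
- Stobbe condensation of 1 with dimethyl succinate (NaOMe, MeOH, reflux) gives (E)‑4‑[3,4‑bis(benzyloxy)phenyl]‑3‑(methoxycarbonyl)but‑3‑enoic acid F1.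
- The free acid of F1 is joined to (1S)‑(−)‑2,10‑camphorsultam F11 through its mixed pivalic anhydride to give the N‑acyl sultam F2.
- Boron‑enolate aldol addition to 9 (Et2BOTf, iPr2NEt, CH2Cl2, −78 °C) sets C2 under auxiliary control and gives the β‑hydroxy imide F3, whose carbinol configuration is immaterial.
- TFA in CH2Cl2 at 0 °C ionises the benzylic alcohol. Ring A attacks the cation para to its 3‑benzyloxy group, a Friedel–Crafts closure of C1–C8a that places ring C trans to the C2 acyl group. The MOM group falls off in the same operation, giving the phenolic trans‑1,2‑dihydronaphthalene sultam F4.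
- NaOMe in MeOH as in step 12 then gives 25. The antipodal sultam is used if the aldol shows the other sense.

Step 11. Competing removal of C1–H would erode the C1 configuration or shift the alkene to C1=C2, and traces of air would aromatise the dienolate.
- The fallback sets out from 20 and returns at 23, and it works by switching off the competing acidifying group.
- SN2 demethylation of the C3 ester (LiI, pyridine, 100 °C) gives the C3 carboxylic acid F5.
- With two equivalents of LiHMDS the carboxylate forms first and no longer acidifies C1–H, so only C4–H is removed.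
- AcOH quench and DBU equilibration as before give the trans‑1,2‑dihydronaphthalene C3 acid F6, and TMSCHN2 in toluene–MeOH re‑esterifies it to 23.

Step 16. Reversible addition with the bulky α‑aryloxy phosphonate and the electron‑rich aldehyde may erode kinetic control and let the more stable (Z) isomer form, and partial deprotonation at C2 may occur.
- The fallback sets out from 1 and 25 and returns at 30. The geometry is fixed stereospecifically on a small fragment, and the C–O bond is made by cross‑coupling.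
- Corey–Fuchs reaction of 1 (CBr4, PPh3, CH2Cl2) gives 1,2‑bis(benzyloxy)‑4‑(2,2‑dibromoethenyl)benzene F7.
- n‑BuLi followed by ClCO2Me gives methyl 3‑[3,4‑bis(benzyloxy)phenyl]prop‑2‑ynoate F8.
- Syn‑hydrostannylation (Bu3SnH, Pd(PPh3)4) gives methyl (E)‑3‑[3,4‑bis(benzyloxy)phenyl]‑2‑(tributylstannyl)prop‑2‑enoate F9.
- Iododestannylation (I2, CH2Cl2, 0 °C) proceeds with retention and gives methyl (E)‑3‑[3,4‑bis(benzyloxy)phenyl]‑2‑iodoprop‑2‑enoate F10.
- Ullmann‑type O‑vinylation of 25 with F10 (CuI, N,N‑dimethylglycine, Cs2CO3, dioxane, 80 °C) keeps the alkene geometry and gives 30.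

**Further compounds**
F1 | step 10 | (E)‑4‑[3,4‑bis(benzyloxy)phenyl]‑3‑(methoxycarbonyl)but‑3‑enoic acid | COC(=O)/C(CC(=O)O)=C/c1ccc(OCc2ccccc2)c(OCc2ccccc2)c1
F2 | step 10 | N‑acyl (1S)‑camphorsultam of F1 | CC1(C)[C@@H]2CC[C@]13CS(=O)(=O)N([C@@H]3C2)C(=O)C/C(=C\c1ccc(OCc2ccccc2)c(OCc2ccccc2)c1)C(=O)OC
F3 | step 10 | aldol adduct of F2 and 9 (C2 as in the target, carbinol carbon unassigned) | CC1(C)[C@@H]2CC[C@]13CS(=O)(=O)N([C@@H]3C2)C(=O)[C@@H](C(O)c1ccc(OCc2ccccc2)c(OCOC)c1)/C(=C\c1ccc(OCc2ccccc2)c(OCc2ccccc2)c1)C(=O)OC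
F4 | step 10 | (1R,2S)‑trans‑1,2‑dihydronaphthalene acyl sultam with free 3'‑OH | CC1(C)[C@@H]2CC[C@]13CS(=O)(=O)N([C@@H]3C2)C(=O)[C@@H]1C(C(=O)OC)=Cc2cc(OCc3ccccc3)c(OCc3ccccc3)cc2[C@H]1c1ccc(OCc2ccccc2)c(O)c1
F5 | step 11 | (1R)‑1,4‑dihydronaphthalene 2‑acylsultam 3‑carboxylic acid | CC1(C)C2CCC13CS(=O)(=O)N(C3C2)C(=O)C1=C(C(=O)O)Cc2cc(OCc3ccccc3)c(OCc3ccccc3)cc2[C@H]1c1ccc(OCc2ccccc2)c(OCOC)c1
F6 | step 11 | (1R,2S)‑trans‑1,2‑dihydronaphthalene 2‑acylsultam 3‑carboxylic acid | CC1(C)C2CCC13CS(=O)(=O)N(C3C2)C(=O)[C@@H]1C(C(=O)O)=Cc2cc(OCc3ccccc3)c(OCc3ccccc3)cc2[C@H]1c1ccc(OCc2ccccc2)c(OCOC)c1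
F7 | step 16 | 1,2‑bis(benzyloxy)‑4‑(2,2‑dibromoethenyl)benzene | BrC(Br)=Cc1ccc(OCc2ccccc2)c(OCc2ccccc2)c1
F8 | step 16 | methyl 3‑[3,4‑bis(benzyloxy)phenyl]prop‑2‑ynoate | COC(=O)C#Cc1ccc(OCc2ccccc2)c(OCc2ccccc2)c1
F9 | step 16 | methyl (E)‑3‑[3,4‑bis(benzyloxy)phenyl]‑2‑(tributylstannyl)prop‑2‑enoate | COC(=O)/C(=C\c1ccc(OCc2ccccc2)c(OCc2ccccc2)c1)[Sn](CCCC)(CCCC)CCCC
F10 | step 16 | methyl (E)‑3‑[3,4‑bis(benzyloxy)phenyl]‑2‑iodoprop‑2‑enoate | COC(=O)/C(I)=C\c1ccc(OCc2ccccc2)c(OCc2ccccc2)c1
F11 | step 10 | (1S)‑(−)‑2,10‑camphorsultam (for the aldol fallback) | CC1(C)[C@@H]2CC[C@]13CS(=O)(=O)N[C@@H]3C2
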